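## Analysis of the target

Plakortone N is a cis-fused furo[3,2-b]furan-2-one. A γ-lactone (O1, C2, C3, C3a, C6a) shares the C3a–C6a bond with a tetrahydrofuran (C3a, O4, C5, C6, C6a). C6a carries a methyl group; C5 carries a methyl group and an unbranched 12-(4-hydroxyphenyl)dodecyl chain.

The three stereocentres are (3aS,5S,6aS). C3a is the only one bearing hydrogen; C6a and C5 are fully substituted carbons bonded to oxygen. The ring fusion is cis, and at C5 the methyl group lies on the face of the lactone ring while the chain lies on the open face.

Sensitive features are the β-alkoxy lactone (C3a–O4 is β to the carbonyl, so base can open the ether ring by elimination), the tertiary ethers (ionisable by strong acid) and the free phenol. The chain has no functionality besides the arene and offers no handle for stereocontrol.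

The difficulty sits at C5: a quaternary ether carbon whose two carbon substituents (methyl, n-alkyl) are nearly equal in size, placed 1,3 to the quaternary C6a across the C6 methylene.

The strategy rests on the two tertiary C–O bonds, C6a–O1 and C5–O4, which flank C6, with O4 sitting on the carbon next to C6a. Each tertiary carbon can be the substituted end of a trisubstituted epoxide opened with inversion, and the first opening releases the oxygen that performs the second. If the C5 chain is shortened to an oxygenated two-carbon stub (C1′, C2′), C5 and C1′ become the carbons of a 2,3-epoxy alcohol derivative. The configuration of C5 is then fixed by an epoxidation reagent, not by telling methyl from alkyl.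

## Retrosynthetic reasoning

**Chain, C1′–C2′.** Target 24 is cut between the first and second chain carbons. Alkene 23 (hydrogenation, which also frees the phenol from its benzyl ether) leads back to aldehyde 16 and ylide 22, made from phosphonium salt 21. The cut is made here because the chain is stereochemically silent, so the whole stereochemical problem moves to a ten-carbon core. The carbonyl carbon of 16 is the C1′ left from the epoxy alcohol stub. The Wittig reaction only has to add to a non-enolisable aldehyde without touching the lactone.

**Stub, C1′–C2′ glycol cleavage.** Aldehyde 16 comes from diol 15 by periodate cleavage, and 15 from silyl ether 14 by desilylation. The secondary hydroxyl on C1′ of 14 is the by-product of the ring-forming step, so nothing has to be installed to enable the cleavage.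

**Both rings, C6a–O1 and C5–O4.** Bicycle 14 is opened at its two tertiary C–O bonds to the skipped bis-epoxy tert-butyl ester 12. In the forward direction acid lets the ester carbonyl open the C3–C4 epoxide at C4 (chain numbering of 12; C4 becomes C6a), with loss of the tert-butyl group. The hydroxyl set free on C3 (C3a) then opens the C6–C7 epoxide at C6 (C5). Both openings invert, so (4R) and (6S) in 12 become (6aS) and the required C5 configuration, while C3 and C7 are carried through unchanged. The reverse order is not available: the oxygen of the first epoxide could reach C6 only through a four-membered ring fused to the oxirane. The cascade therefore has to start at the ester.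

**Four stereocentres, two epoxides.** Bis-epoxide 12 is taken back to diene ester 11. Epoxidation is stereospecific, so the cis relation of the two chain arms on the C3–C4 epoxide requires the 3Z alkene and the 6,7-epoxide requires the 6E alkene. A chiral dioxirane (Shi epoxidation) sets the face of a trisubstituted alkene by the position of its single vinylic hydrogen. On that basis one enantiomer of the ketone catalyst is predicted to deliver (3S,4R) at the Z alkene and (6S,7S) at the E alkene, so both epoxides are installed in one operation. This prediction is by model and is not verified on a closely related Z substrate.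

**Ester from alcohol.** The β,γ-unsaturated tert-butyl ester 11 comes from acid 10 and this from homoallylic alcohol 8. The ester is introduced late because its doubly activated α-protons would not survive the organometallic steps. The alcohol oxidation state is also what the chosen alkenyl building block delivers.

**Skipped diene, C4–C5.** Alcohol 8 is cut at the sp2–sp3 bond between the two alkenes into Z-alkenylstannane 4 and E-allylic bromide 7. The polarity is chosen so that the Z geometry travels on a configurationally stable alkenyl–metal bond. Only the E alkene passes through a π-allyl palladium intermediate, where its syn arrangement is the stable one.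

**Z-alkenyl fragment.** Stannane 4 is traced to 2,3-dihydrofuran 1. Lithiation gives 2, and a 1,2-metalate rearrangement of its cuprate gives 3 with methyl trans and the metal cis to the hydroxyethyl arm. That is the required trisubstituted geometry, obtained in one flask together with the correct carbon count for the later acid.

**E-allyl fragment.** Bromide 7 comes from bromo alcohol 6 by silylation, and 6 from commercial bromo ester 5 by hydride reduction. The TBDPS group put on here is the one that survives to 14.

**Side chain.** Phosphonium salt 21 comes from bromide 20, made by copper-catalysed coupling of the Grignard reagent 19 of aryl bromide 17 with an excess of dibromide 18.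

## Alternatives that were turned down

**Alternative 1:** The core is cut at C3–C3a and at the bond from C5 to the carbon that will become its methyl group.
- Forward key step: Rh2(DOSP)4 (a chiral dirhodium tetraprolinate, divalent rhodium; the enantiomer that delivers A1 as drawn) turns the siloxy vinyldiazoacetate A3 into a vinylcarbenoid. It cyclopropanates furan A2 at the C4–C5 bond, and a Cope rearrangement then gives the oxa-bridged seven-membered ring A1. Retro-Claisen ring opening, lactonisation onto the ring alkene at C6a and reductive decarboxylation of the C5 acetic acid arm would follow.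
- For it: two C–C bonds and both C3a and C5 are set in one catalyst-controlled step. The methyl/alkyl problem at C5 is solved by topology, because the future methyl is tied into the ring. The chain is present from the start, so no late olefination is needed. On convergence it is stronger than the chosen route.
- Against it: the Cope step must form a bond to the fully substituted, chain-bearing α-carbon of A2, and cyclopropanation must occur next to the ring methyl. Electron-rich substituted furans tend to unravel to open-chain trienes with donor/acceptor carbenoids. After A1 a long sequence remains, including a radical decarboxylation to remove a carbon that served only as scaffold. C6a is still to be set, and A2 with its long chain has to be built first.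
- Comparison: the chosen route gives up convergence. In exchange, every stereocentre comes from a predictable epoxidation and all risk is kept in one well-precedented type of ring closure.

**Alternative 2:** The tetrahydrofuran is cut at C5–C6 and O4–C3a.
- Forward key step: SnCl4 (tetravalent tin) activates keto ester A6. The terminal carbon of allylsilane A5 attacks the ketone, silicon shifts to C6a, and the ketone oxygen closes on C3a to give A4. Tamao–Fleming oxidation of C6a–Si, lactonisation and reduction of the C5 ester to methyl would follow.
- For it: one stereocentre in A5 is relayed to three, the ether ring and the chain are assembled convergently, and the C–Si bond is a masked C6a–O bond with the correct configuration.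
- Against it: a ketone flanked by an ester and a long alkyl group is a weaker and less face-biased electrophile than the aldehydes for which such annulations are reliable. The tertiary β-silyl cation from the 2-methyl-substituted A5 can simply lose silicon (plain allylation). Oxidising a quaternary dimethylphenylsilyl group is demanding. Turning the C5 ester into a methyl group means a deoxygenation at a neopentyl position, costing several steps.
- Comparison: it is as strong as the chosen route on convergence. The chosen route avoids redox adjustment at a quaternary carbon and needs no stoichiometric chiral fragment.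

**Alternative 3:** Only O4–C5 is cut.
- Forward key step: Co(modp)2 [bis(1-morpholinocarbamoyl-4,4-dimethylpentane-1,3-dionato)cobalt, divalent cobalt] under O2 adds the C3a hydroxyl of hydroxy lactone A8 to its methallyl alkene (Mukaiyama aerobic oxidative cyclisation). The ether ring closes and the terminal carbon ends as the hydroxymethyl group of A7.
- For it: A7 is one oxidation away from aldehyde 16 of the present route, so the end game is shorter than here by two steps and needs no protecting group. The trans preference of this cyclisation is well established for open-chain 5-hydroxyalkenes. On step count after the key step it is stronger.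
- Against it: C5 is set under substrate control where the two alkene faces differ only by methyl versus the incipient CH2 radical, with the alcohol locked on a lactone ring next to a quaternary carbon. The acyclic trans rule does not transfer safely. A8 already contains two adjacent stereocentres, one quaternary, that need an asymmetric route of their own. Tertiary ether formation by this method is often accompanied by reductive termination.
- Comparison: the chosen route is longer after the key step, but all three configurations are placed by reagent control and C5 does not depend on the bias of the ring.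

Key step: step 8

Remark on the chemistry: the L-fructose-derived enantiomer of the Shi ketone (1,2:4,5-di-O-isopropylidene-β-L-erythro-2,3-hexodiulo-2,6-pyranose) is taken as purchasable, and commercial bromo ester 5 is used as the pure E isomer.

## Route

Chain numbering of 8–12 maps onto the core as C3 = C3a, C4 = C6a, C5 = C6, C6 = C5, C7 = C1′, C8 = C2′.

Step 1
Reactants: 1 2,3-dihydrofuran
Product: 4 (3Z)-4-(tributylstannyl)pent-3-en-1-ol, via 5-lithio-2,3-dihydrofuran 2 (not isolated), via alkenyl(methyl)cuprate 3 (not isolated)
Conditions: t-BuLi, THF/pentane, −78 → 0 °C; Me2CuLi (from MeLi, CuI), Et2O/Me2S, −78 °C → rt; Bu3SnCl, −78 °C → rt; aq. NH4Cl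
Reagents that add atoms: lithium dimethylcuprate [Li+].C[Cu-]C (one methyl group); tributyltin chloride CCCC[Sn](Cl)(CCCC)CCCC
Why: α-Lithiation of the enol ether and cuprate formation are followed by a 1,2-metalate rearrangement of the α-alkoxyalkenyl cuprate, a known reaction type: methyl migrates from copper to the metal-bearing carbon with inversion as the ring C–O bond breaks, so copper ends cis and methyl trans to the oxidoethyl arm. Stannylation of the alkenyl–copper bond with retention should fix the Z trisubstituted alkene.

Step 2
Reactants: 5 ethyl (2E)-4-bromo-3-methylbut-2-enoate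
Product: 6 (2E)-4-bromo-3-methylbut-2-en-1-ol
Conditions: i-Bu2AlH (2.2 equiv), CH2Cl2, −78 °C; aq. KNaC4H4O6 work-up
Reagents that add atoms: none
Why: 1,2-Reduction of the conjugated ester by the aluminium hydride at low temperature, where the primary allylic bromide is not reduced; the alkene geometry is untouched.

Step 3
Reactants: 6 (2E)-4-bromo-3-methylbut-2-en-1-ol
Product: 7 {[(2E)-4-bromo-3-methylbut-2-en-1-yl]oxy}(tert-butyl)diphenylsilane
Conditions: TBDPSCl, imidazole, CH2Cl2, 0 °C
Reagents that add atoms: tert-butyl(chloro)diphenylsilane CC(C)(C)[Si](Cl)(c1ccccc1)c1ccccc1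
Why: Imidazole-promoted O-silylation of a primary alcohol; run cold and briefly so that silylation outruns N-alkylation of imidazole by the allylic bromide.

Step 4
Reactants: 4 (3Z)-4-(tributylstannyl)pent-3-en-1-ol; 7 {[(2E)-4-bromo-3-methylbut-2-en-1-yl]oxy}(tert-butyl)diphenylsilane
Product: 8 (3Z,6E)-8-[(tert-butyldiphenylsilyl)oxy]-4,6-dimethylocta-3,6-dien-1-ol
Conditions: Pd2(dba)3 (2.5 mol %), tri(2-furyl)phosphine (10 mol %), THF, 45 °C
Reagents that add atoms: none
Why: Stille coupling: zerovalent palladium adds to the allylic bromide to give the syn π-allyl complex of the E alkene, the alkenyl group transfers from tin with retention, and reductive elimination at the unsubstituted allyl terminus should give the linear skipped diene with both geometries intact. The free hydroxyl and the silyl ether are inert.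

Step 5
Reactants: 8 (3Z,6E)-8-[(tert-butyldiphenylsilyl)oxy]-4,6-dimethylocta-3,6-dien-1-ol
Product: 10 (3Z,6E)-8-[(tert-butyldiphenylsilyl)oxy]-4,6-dimethylocta-3,6-dienoic acid, via dienal 9 (not isolated)
Conditions: TEMPO (0.2 equiv), PhI(OAc)2 (2.2 equiv), MeCN/H2O (1:1), rt
Reagents that add atoms: water O
Why: Oxoammonium oxidation of the primary alcohol to the aldehyde and of its hydrate to the acid in one flask; the medium is only weakly acidic, so the β,γ-alkene is not expected to move into conjugation and the silyl ether should survive.

Step 6
Reactants: 10 (3Z,6E)-8-[(tert-butyldiphenylsilyl)oxy]-4,6-dimethylocta-3,6-dienoic acid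
Product: 11 tert-butyl (3Z,6E)-8-[(tert-butyldiphenylsilyl)oxy]-4,6-dimethylocta-3,6-dienoate
Conditions: O-tert-butyl-N,N′-diisopropylisourea, CH2Cl2, rt
Reagents that add atoms: O-tert-butyl-N,N′-diisopropylisourea CC(C)NC(=NC(C)C)OC(C)(C)C
Why: The acid protonates the isourea and the carboxylate captures the tert-butyl group (O-alkylation with loss of the urea); no base or strong acid is present, so the skipped diene and the β,γ-unsaturation are not disturbed.

Step 7
Reactants: 11 tert-butyl (3Z,6E)-8-[(tert-butyldiphenylsilyl)oxy]-4,6-dimethylocta-3,6-dienoate
Product: 12 tert-butyl (3S,4R,6S,7S)-8-[(tert-butyldiphenylsilyl)oxy]-3,4:6,7-diepoxy-4,6-dimethyloctanoate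
Conditions: L-fructose-derived Shi ketone (0.6 equiv), KHSO5 (as 2KHSO5·KHSO4·K2SO4), K2CO3, Bu4NHSO4, aq. Na2B4O7/Na2(EDTA) buffer, MeCN/CH2(OMe)2, 0 °C
Reagents that add atoms: potassium peroxymonosulfate [K+].[O-]S(=O)(=O)OO
Why: Shi epoxidation: the chiral dioxirane transfers oxygen through a spiro transition state in which the single vinylic hydrogen of each trisubstituted alkene takes the hindered position. The same catalyst enantiomer should therefore attack the face giving (3S,4R) at the Z alkene and (6S,7S) at the E alkene; the latter is the sense that titanium/L-(+)-tartrate gives on the free allylic alcohol. The additions are syn, so alkene geometry becomes relative configuration, and all four new stereocentres are reagent-controlled.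

Step 8
Reactants: 12 tert-butyl (3S,4R,6S,7S)-8-[(tert-butyldiphenylsilyl)oxy]-3,4:6,7-diepoxy-4,6-dimethyloctanoate
Product: 14 (3aS,5R,6aS)-5-[(1S)-2-[(tert-butyldiphenylsilyl)oxy]-1-hydroxyethyl]-5,6a-dimethyltetrahydrofuro[3,2-b]furan-2(3H)-one, via epoxy hydroxy lactone 13 (not isolated)
Conditions: (+)-10-camphorsulfonic acid (0.2 equiv), CH2Cl2, 0 °C → rt
Reagents that add atoms: none
Why: Protonation of the C3–C4 epoxide lets the ester carbonyl oxygen attack the tertiary carbon C4 from the side opposite the breaking C–O bond; the tert-butyl group of the resulting dialkoxycarbenium ion leaves as 2-methylpropene, which gives hydroxy lactone 13 and returns the proton. This first closure is five-membered and endo with respect to the epoxide (both epoxide carbons end in the ring); the only alternative is a four-membered closure at C3, and the tertiary carbon carries the developing positive charge. The freed C3 hydroxyl then opens the protonated C6–C7 epoxide at its tertiary carbon C6 in a 5-exo closure, again with inversion, forming the tetrahydrofuran; attack at C7 would be 6-endo at a secondary carbon deactivated by the silyloxymethyl group. The two new ring stereocentres C6a and C5 are thus the inverted C4 and C6 of the epoxides, C3a and C1′ keep the configuration set in step 7, and the Z geometry of the former C3=C4 alkene places the hydroxyl and the C5 methylene cis on the lactone, so the second ring can only be cis-fused. The closest known reactions are the acid-induced lactonisation of β,γ-epoxy esters and acid-promoted polyepoxide cascades terminated by a tert-butyl ester or carbonate. The ester-first order is the only productive one, because the oxygen of the first epoxide could reach C6 only through a four-membered ring fused to the oxirane. The step needs clean inversion at two tertiary carbons; a catalytic sulfonic acid in a non-nucleophilic solvent at low temperature, with an internal nucleophile placed for a five-membered closure each time, is chosen to keep free tertiary cations from forming. The TBDPS ether should be stable here and keeps the primary oxygen from competing.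

Step 9
Reactants: 14 (3aS,5R,6aS)-5-[(1S)-2-[(tert-butyldiphenylsilyl)oxy]-1-hydroxyethyl]-5,6a-dimethyltetrahydrofuro[3,2-b]furan-2(3H)-one
Product: 15 (3aS,5R,6aS)-5-[(1S)-1,2-dihydroxyethyl]-5,6a-dimethyltetrahydrofuro[3,2-b]furan-2(3H)-one
Conditions: Bu4NF, AcOH, THF, 0 °C → rt
Reagents that add atoms: none
Why: Fluoride cleaves the Si–O bond; buffering with acetic acid keeps the liberated alkoxide from triggering β-elimination of the β-alkoxy lactone.

Step 10
Reactants: 15 (3aS,5R,6aS)-5-[(1S)-1,2-dihydroxyethyl]-5,6a-dimethyltetrahydrofuro[3,2-b]furan-2(3H)-one
Product: 16 (3aS,5R,6aS)-5,6a-dimethyl-2-oxohexahydrofuro[3,2-b]furan-5-carbaldehyde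
Conditions: NaIO4, THF/H2O, 0 °C → rt
Reagents that add atoms: none
Why: Periodate glycol cleavage (Malaprade reaction) of the terminal 1,2-diol: C2′ leaves as formaldehyde and C1′ becomes the aldehyde on the quaternary C5, which has no α-hydrogen and cannot epimerise.

Step 11
Reactants: 17 1-(benzyloxy)-4-bromobenzene; 18 1,11-dibromoundecane
Product: 20 1-(benzyloxy)-4-(11-bromoundecyl)benzene, via [4-(benzyloxy)phenyl]magnesium bromide 19 (not isolated)
Conditions: Mg, THF, reflux; then 18 (3 equiv), Li2CuCl4 (3 mol %), THF/NMP, 0 °C → rt
Reagents that add atoms: none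
Why: Grignard formation followed by copper-catalysed sp2–sp3 coupling with a primary alkyl bromide; the excess of dibromide suppresses double arylation and is recovered, and the benzyl ether is inert.

Step 12
Reactants: 20 1-(benzyloxy)-4-(11-bromoundecyl)benzene
Product: 21 {11-[4-(benzyloxy)phenyl]undecyl}triphenylphosphonium bromide
Conditions: PPh3, MeCN, reflux
Reagents that add atoms: triphenylphosphine c1ccc(cc1)P(c1ccccc1)c1ccccc1
Why: Quaternisation of the phosphine by the primary bromide (bimolecular substitution).

Step 13
Reactants: 16 (3aS,5R,6aS)-5,6a-dimethyl-2-oxohexahydrofuro[3,2-b]furan-5-carbaldehyde; 21 {11-[4-(benzyloxy)phenyl]undecyl}triphenylphosphonium bromide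
Product: 23 (3aS,5R,6aS)-5-{(1Z)-12-[4-(benzyloxy)phenyl]dodec-1-en-1-yl}-5,6a-dimethyltetrahydrofuro[3,2-b]furan-2(3H)-one, via phosphonium ylide 22 (not isolated)
Conditions: NaN(SiMe3)2 (0.95 equiv), THF, −78 → 0 °C; then 16, −78 °C → rt
Reagents that add atoms: none
Why: Wittig reaction of a non-stabilised ylide with a non-enolisable α-alkoxy aldehyde; addition at −78 °C should be much faster than attack on or deprotonation of the lactone, and a slight deficit of base leaves no free amide. The Z alkene is expected to predominate, but the geometry is irrelevant because the alkene is hydrogenated next.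

Step 14
Reactants: 23 (3aS,5R,6aS)-5-{(1Z)-12-[4-(benzyloxy)phenyl]dodec-1-en-1-yl}-5,6a-dimethyltetrahydrofuro[3,2-b]furan-2(3H)-one
Product: 24 (3aS,5S,6aS)-5-[12-(4-hydroxyphenyl)dodecyl]-5,6a-dimethyltetrahydrofuro[3,2-b]furan-2(3H)-one (plakortone N)
Conditions: H2 (1 atm), Pd/C (10 %), EtOAc/EtOH, rt
Reagents that add atoms: none
Why: Heterogeneous hydrogenation saturates the disubstituted alkene and hydrogenolyses the benzyl ether in one operation; the lactone and the tertiary ethers are inert. No stereocentre is touched: the change of the C5 descriptor from R to S comes only from the priority change of the side chain.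

## Compound list

1 | 2,3-dihydrofuran | C1CC=CO1 | starting material
2 | 5-lithio-2,3-dihydrofuran | [Li]C1=CCCO1 | intermediate (not isolated)
3 | dilithium methyl[(2Z)-5-oxidopent-2-en-2-yl]cuprate | [Li+].[Li+].[O-]CC/C=C(/C)[Cu-]C | intermediate (not isolated)
4 | (3Z)-4-(tributylstannyl)pent-3-en-1-ol | OCC/C=C(/C)[Sn](CCCC)(CCCC)CCCC | intermediate
5 | ethyl (2E)-4-bromo-3-methylbut-2-enoate | CCOC(=O)/C=C(\C)CBr | starting material
6 | (2E)-4-bromo-3-methylbut-2-en-1-ol | OC/C=C(\C)CBr | intermediate
7 | {[(2E)-4-bromo-3-methylbut-2-en-1-yl]oxy}(tert-butyl)diphenylsilane | BrC/C(C)=C/CO[Si](c1ccccc1)(c1ccccc1)C(C)(C)C | intermediate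
8 | (3Z,6E)-8-[(tert-butyldiphenylsilyl)oxy]-4,6-dimethylocta-3,6-dien-1-ol | OCC/C=C(/C)C/C(C)=C/CO[Si](c1ccccc1)(c1ccccc1)C(C)(C)C | intermediate
9 | (3Z,6E)-8-[(tert-butyldiphenylsilyl)oxy]-4,6-dimethylocta-3,6-dienal | O=CC/C=C(/C)C/C(C)=C/CO[Si](c1ccccc1)(c1ccccc1)C(C)(C)C | intermediate (not isolated)
10 | (3Z,6E)-8-[(tert-butyldiphenylsilyl)oxy]-4,6-dimethylocta-3,6-dienoic acid | OC(=O)C/C=C(/C)C/C(C)=C/CO[Si](c1ccccc1)(c1ccccc1)C(C)(C)C | intermediate
11 | tert-butyl (3Z,6E)-8-[(tert-butyldiphenylsilyl)oxy]-4,6-dimethylocta-3,6-dienoate | CC(C)(C)OC(=O)C/C=C(/C)C/C(C)=C/CO[Si](c1ccccc1)(c1ccccc1)C(C)(C)C | intermediate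
12 | tert-butyl (3S,4R,6S,7S)-8-[(tert-butyldiphenylsilyl)oxy]-3,4:6,7-diepoxy-4,6-dimethyloctanoate | CC(C)(C)OC(=O)C[C@@H]1O[C@]1(C)C[C@]2(C)O[C@H]2CO[Si](c3ccccc3)(c4ccccc4)C(C)(C)C | intermediate (precursor of the key step)
13 | (4S,5S)-5-{[(2S,3S)-3-{[(tert-butyldiphenylsilyl)oxy]methyl}-2-methyloxiran-2-yl]methyl}-4-hydroxy-5-methyloxolan-2-one | O=C1C[C@H](O)[C@](C)(C[C@]2(C)O[C@H]2CO[Si](c3ccccc3)(c4ccccc4)C(C)(C)C)O1 | intermediate (not isolated)
14 | (3aS,5R,6aS)-5-[(1S)-2-[(tert-butyldiphenylsilyl)oxy]-1-hydroxyethyl]-5,6a-dimethyltetrahydrofuro[3,2-b]furan-2(3H)-one | C[C@]1([C@@H](O)CO[Si](c3ccccc3)(c4ccccc4)C(C)(C)C)C[C@]2(C)OC(=O)C[C@@H]2O1 | intermediate (product of the key step)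
15 | (3aS,5R,6aS)-5-[(1S)-1,2-dihydroxyethyl]-5,6a-dimethyltetrahydrofuro[3,2-b]furan-2(3H)-one | C[C@]1([C@@H](O)CO)C[C@]2(C)OC(=O)C[C@@H]2O1 | intermediate
16 | (3aS,5R,6aS)-5,6a-dimethyl-2-oxohexahydrofuro[3,2-b]furan-5-carbaldehyde | C[C@]1(C=O)C[C@]2(C)OC(=O)C[C@@H]2O1 | intermediate
17 | 1-(benzyloxy)-4-bromobenzene | Brc1ccc(OCc2ccccc2)cc1 | starting material
18 | 1,11-dibromoundecane | BrCCCCCCCCCCCBr | starting material
19 | [4-(benzyloxy)phenyl]magnesium bromide | Br[Mg]c1ccc(OCc2ccccc2)cc1 | intermediate (not isolated)
20 | 1-(benzyloxy)-4-(11-bromoundecyl)benzene | BrCCCCCCCCCCCc1ccc(OCc2ccccc2)cc1 | intermediate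
21 | {11-[4-(benzyloxy)phenyl]undecyl}triphenylphosphonium bromide | [Br-].c1ccc(cc1)[P+](CCCCCCCCCCCc1ccc(OCc2ccccc2)cc1)(c1ccccc1)c1ccccc1 | intermediate
22 | {11-[4-(benzyloxy)phenyl]undecylidene}triphenylphosphorane | c1ccc(cc1)P(=CCCCCCCCCCCc1ccc(OCc2ccccc2)cc1)(c1ccccc1)c1ccccc1 | intermediate (not isolated)
23 | (3aS,5R,6aS)-5-{(1Z)-12-[4-(benzyloxy)phenyl]dodec-1-en-1-yl}-5,6a-dimethyltetrahydrofuro[3,2-b]furan-2(3H)-one | C[C@]1(/C=C\CCCCCCCCCCc3ccc(OCc4ccccc4)cc3)C[C@]2(C)OC(=O)C[C@@H]2O1 | intermediate
24 | (3aS,5S,6aS)-5-[12-(4-hydroxyphenyl)dodecyl]-5,6a-dimethyltetrahydrofuro[3,2-b]furan-2(3H)-one, plakortone N | C[C@]1(CCCCCCCCCCCCc2ccc(O)cc2)C[C@]2(C)OC(=O)C[C@@H]2O1 | target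

## Step count and least certain steps

Total: 14 steps. Longest linear sequence: 11 steps (5 → 6 → 7 → 8 → 10 → 11 → 12 → 14 → 15 → 16 → 23 → 24; steps 2–10, 13, 14).

**Step 8 (key step).** The most likely failure is acid ionisation of the silyloxymethyl epoxide before the lactone has formed. The tert-butyl ester carbonyl is only a moderate nucleophile and both epoxides are trisubstituted, so a free tertiary cation at C6 could lead to hydride shift (Meinwald-type rearrangement) or to loss of configuration at C5.
Fallback, from acid 10 back to 14: epoxidise the potassium salt of 10 under the conditions of step 7 to the bis-epoxy acid F1, held as its carboxylate in the basic medium. Bring the extract to about pH 4, where the partly ionised carboxylic acid is both a stronger internal nucleophile and its own proton source for the first opening. Let pyridinium p-toluenesulfonate in CH2Cl2 complete the ether ring, giving 14 without a strong acid ever meeting the bis-epoxide.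

**Step 7.** Two processes threaten it. Epoxidation of the inductively deactivated, silyl-shielded allylic-ether alkene may be slow and less face-selective while the ketone is consumed by Baeyer–Villiger oxidation. The β,γ-epoxy ester may undergo base-induced β-elimination in the carbonate buffer.
Fallback, from 11 back to 12: remove the silyl group with HF·pyridine to give the allylic alcohol F2. Epoxidise it by Sharpless asymmetric epoxidation (Ti(OiPr)4, L-(+)-diethyl tartrate, t-BuOOH, 4 Å sieves, CH2Cl2, −20 °C) to the (2S,3S)-epoxy alcohol F3, the homoallylic Z alkene staying untouched. Silylate to the mono-epoxide F4 and epoxidise only the Z alkene with the same ketone in a shorter, colder run to reach 12.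

**Step 1.** Methyl is a reluctant migrating group. Incomplete rearrangement, protonation of 2, or transfer of methyl and not the alkenyl group to tin would lower the yield, and any leakage of geometry would be carried into 12.
Fallback, from bromide 7 back to 8: couple 7 with but-3-yn-1-ol (CuI, K2CO3, NaI, DMF) to the skipped enyne alcohol F5. Carry out a hydroxyl-directed syn carbomagnesiation with MeMgBr and Fe(acac)3 (iron tris(acetylacetonate), trivalent iron) in THF. Methyl is delivered to the distal alkyne carbon and magnesium to the proximal one, and protonation then gives the same 3Z alcohol 8 without tin or copper.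

**Step 4.** Transmetalation from a stannane that is substituted at the metal-bearing carbon and at the cis position is slow. Protodestannylation, reduction or dimerisation of the allyl partner, and syn/anti equilibration of the 2-methyl-substituted π-allyl intermediate (erosion of the 6E geometry) may compete.
Fallback, from 1 and 7 back to 8: omit tin and palladium and add bromide 7 directly to cuprate 3 generated as in step 1. Allylic substitution at the primary carbon with retention at the alkenyl carbon gives 8 in the same flask (no new compound, F0).

**Step 13.** The ylide may act as a base on the lactone (C3–H), leading to β-elimination of O4 and opening of the ether ring, or may add sluggishly to the hindered neopentyl-type aldehyde.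
Fallback, from 16 and 20 back to 24: convert bromide 20 into the Grignard reagent F6 (Mg, THF), transmetalate to the less basic organocerium with CeCl3, and add it to 16 at −78 °C to give the secondary alcohol F7 as a mixture of carbinol epimers. Acylate under neutral conditions with 1,1′-thiocarbonyldiimidazole to the imidazolide F8 and reduce with Bu3SnH/AIBN (Barton–McCombie deoxygenation) to the benzyl ether F9. Hydrogenolysis as in step 14 gives 24.

## Further compounds

F1 | step 8 | (3S,4R,6S,7S)-8-[(tert-butyldiphenylsilyl)oxy]-3,4:6,7-diepoxy-4,6-dimethyloctanoic acid | OC(=O)C[C@@H]1O[C@]1(C)C[C@]2(C)O[C@H]2CO[Si](c3ccccc3)(c4ccccc4)C(C)(C)C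
F2 | step 7 | tert-butyl (3Z,6E)-8-hydroxy-4,6-dimethylocta-3,6-dienoate | CC(C)(C)OC(=O)C/C=C(/C)C/C(C)=C/CO
F3 | step 7 | tert-butyl (3Z)-5-[(2S,3S)-3-(hydroxymethyl)-2-methyloxiran-2-yl]-4-methylpent-3-enoate | CC(C)(C)OC(=O)C/C=C(/C)C[C@]1(C)O[C@H]1CO
F4 | step 7 | tert-butyl (3Z)-5-[(2S,3S)-3-{[(tert-butyldiphenylsilyl)oxy]methyl}-2-methyloxiran-2-yl]-4-methylpent-3-enoate | CC(C)(C)OC(=O)C/C=C(/C)C[C@]1(C)O[C@H]1CO[Si](c1ccccc1)(c1ccccc1)C(C)(C)C
F5 | step 1 | (6E)-8-[(tert-butyldiphenylsilyl)oxy]-6-methyloct-6-en-3-yn-1-ol | OCCC#CC/C(C)=C/CO[Si](c1ccccc1)(c1ccccc1)C(C)(C)C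
F0 | step 4 | none | none
F6 | step 13 | {11-[4-(benzyloxy)phenyl]undecyl}magnesium bromide | Br[Mg]CCCCCCCCCCCc1ccc(OCc2ccccc2)cc1
F7 | step 13 | (3aS,5R,6aS)-5-{12-[4-(benzyloxy)phenyl]-1-hydroxydodecyl}-5,6a-dimethyltetrahydrofuro[3,2-b]furan-2(3H)-one (both carbinol epimers) | C[C@]1(C(O)CCCCCCCCCCCc3ccc(OCc4ccccc4)cc3)C[C@]2(C)OC(=O)C[C@@H]2O1
F8 | step 13 | O-{12-[4-(benzyloxy)phenyl]-1-[(3aS,5R,6aS)-5,6a-dimethyl-2-oxohexahydrofuro[3,2-b]furan-5-yl]dodecyl} 1H-imidazole-1-carbothioate | C[C@]1(C(OC(=S)n3ccnc3)CCCCCCCCCCCc3ccc(OCc4ccccc4)cc3)C[C@]2(C)OC(=O)C[C@@H]2O1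
F9 | step 13 | (3aS,5S,6aS)-5-{12-[4-(benzyloxy)phenyl]dodecyl}-5,6a-dimethyltetrahydrofuro[3,2-b]furan-2(3H)-one | C[C@]1(CCCCCCCCCCCCc3ccc(OCc4ccccc4)cc3)C[C@]2(C)OC(=O)C[C@@H]2O1
A1 | alternative 1 | methyl 3-[(tert-butyldimethylsilyl)oxy]-7-methyl-5-{12-[4-(triisopropylsilyloxy)phenyl]dodecyl}-8-oxabicyclo[3.2.1]octa-2,6-diene-2-carboxylate (enantiomer as in the SMILES) | CC(C)[Si](C(C)C)(C(C)C)Oc1ccc(cc1)CCCCCCCCCCCC[C@@]12C=C(C)[C@@H](O1)C(C(=O)OC)=C(O[Si](C)(C)C(C)(C)C)C2
A2 | alternative 1 | 4-methyl-2-{12-[4-(triisopropylsilyloxy)phenyl]dodecyl}furan | Cc1coc(CCCCCCCCCCCCc2ccc(O[Si](C(C)C)(C(C)C)C(C)C)cc2)c1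
A3 | alternative 1 | methyl 3-[(tert-butyldimethylsilyl)oxy]-2-diazobut-3-enoate | COC(=O)C(=[N+]=[N-])C(=C)O[Si](C)(C)C(C)(C)C
A4 | alternative 2 | ethyl 2-{12-[4-(benzyloxy)phenyl]dodecyl}-5-(2-tert-butoxy-2-oxoethyl)-4-[dimethyl(phenyl)silyl]-4-methyloxolane-2-carboxylate (configuration as in the SMILES) | CCOC(=O)[C@]1(CCCCCCCCCCCCc2ccc(OCc3ccccc3)cc2)C[C@](C)([Si](C)(C)c4ccccc4)[C@H](CC(=O)OC(C)(C)C)O1
A5 | alternative 2 | tert-butyl (3R)-3-[dimethyl(phenyl)silyl]-4-methylpent-4-enoate (configuration for ring oxygen entering anti to the migrating silicon) | CC(=C)[C@H]([Si](C)(C)c1ccccc1)CC(=O)OC(C)(C)C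
A6 | alternative 2 | ethyl 14-[4-(benzyloxy)phenyl]-2-oxotetradecanoate | CCOC(=O)C(=O)CCCCCCCCCCCCc1ccc(OCc2ccccc2)cc1
A7 | alternative 3 | (3aS,5R,6aS)-5-(hydroxymethyl)-5,6a-dimethyltetrahydrofuro[3,2-b]furan-2(3H)-one | C[C@]1(CO)C[C@]2(C)OC(=O)C[C@@H]2O1
A8 | alternative 3 | (4S,5S)-4-hydroxy-5-methyl-5-(2-methylprop-2-en-1-yl)oxolan-2-one | CC(=C)C[C@]1(C)OC(=O)C[C@@H]1O
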